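Ring B is cut at C6'–C1', C2'–C3' and C5'–C6' into an ynol silyl ether (C1', C2'–O) and 4-chloro-3-methylcyclobutenone (C3'–C6'). The keto ester is traced back to a phthalide, the alkyne to an ethynyl carbinol (cuts at C≡C–O and carbinol C–C≡C), and the ring A formyl carbon to an ortho-metalation at C2.
The enabling feature is ring B itself: a resorcinol whose C1', between the oxygenated carbons C2' and C6', carries the carbon substituent, with Me on C4' and Cl on C5'. The alkyne supplies C1' and C2'–O; the cyclobutenone supplies C3'–H, C4'–Me, C5'–Cl and C6'–O.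
Forward: ring A benzoate → diethylamide → C2 formylation → ethynyl carbinol → siloxyalkyne; separately propyne and dichloroketene → chlorocyclobutenone; the benzannulation then builds ring B.
After ring B: acid closes the lactone (phthalide), oxygenation of its C3–H opens it to the keto acid, then esterification and desilylation.
Stereochemistry: the target has no stereocentre; the carbinol/phthalide carbon is carried racemic and erased when it becomes the ketone carbon.

Key step: step 8

Remark (assumption): the target SMILES has no stereodescriptor and the benzophenone is not expected to be configurationally stable, so the "single enantiomer" is the achiral compound itself.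
Remark (design): the lactone is carried through alkyne oxidation and ring B formation in ring-opened form (diethylamide plus benzhydryl-type silyl ether). C3–H of a 3-alkynylphthalide is expected to be more acidic than the alkyne C–H, and a siloxyalkyne would not survive the acid that closes a lactone. The phthalide is therefore closed directly after the benzannulation.

Step 1
Reactants: 1 methyl 3-hydroxy-5-methoxybenzoate
Product: 2 methyl 3-methoxy-5-(triisopropylsilyloxy)benzoate
Conditions: TIPSCl, imidazole, DMF, rt
Reagents that add atoms: triisopropylsilyl chloride, CC(C)[Si](Cl)(C(C)C)C(C)C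
Why: Phenol silylation with a silyl chloride and imidazole is routine, and the bulky, non-coordinating OTIPS group survives organolithium reagents and keeps later metalation away from its own ortho positions.

Step 2
Reactants: 2 methyl 3-methoxy-5-(triisopropylsilyloxy)benzoate
Product: 3 N,N-diethyl-3-methoxy-5-(triisopropylsilyloxy)benzamide
Conditions: Et2NH, AlMe3, toluene, 0 → 80 °C
Reagents that add atoms: diethylamine, CCNCC
Why: Trimethylaluminium-mediated ester aminolysis (Weinreb-type amidation) should give the tertiary amide, which directs ring metalation, is not attacked by a neighbouring alkoxide and tolerates LiHMDS, while the aryl silyl ether is inert to the aluminium amide.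

Step 3
Reactants: 3 N,N-diethyl-3-methoxy-5-(triisopropylsilyloxy)benzamide
Product: 5 N,N-diethyl-2-formyl-3-methoxy-5-(triisopropylsilyloxy)benzamide, via aryllithium 4 (not isolated)
Conditions: s-BuLi, TMEDA, THF, −78 °C; DMF, −78 → 0 °C; aq. NH4Cl
Reagents that add atoms: N,N-dimethylformamide, CN(C)C=O
Why: Directed ortho metalation should occur at C2, the position flanked by the strong CONEt2 director and the cooperating OMe group (C6 is shielded by OTIPS), and the aryllithium is formylated by DMF.

Step 4
Reactants: 5 N,N-diethyl-2-formyl-3-methoxy-5-(triisopropylsilyloxy)benzamide; 6 ethynylmagnesium bromide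
Product: 7 rac-N,N-diethyl-2-(1-hydroxyprop-2-yn-1-yl)-3-methoxy-5-(triisopropylsilyloxy)benzamide
Conditions: THF, −20 → 0 °C; aq. NH4Cl
Reagents that add atoms: none
Why: 1,2-Addition of the alkynyl Grignard reagent to the aryl aldehyde should give the propargylic alcohol without touching the tertiary amide, and the new carbinol centre forms as a racemate because nothing controls the face of attack and the centre is later oxidised away.

Step 5
Reactants: 7 rac-N,N-diethyl-2-(1-hydroxyprop-2-yn-1-yl)-3-methoxy-5-(triisopropylsilyloxy)benzamide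
Product: 10 rac-N,N-diethyl-2-[1,3-bis(triisopropylsilyloxy)prop-2-yn-1-yl]-3-methoxy-5-(triisopropylsilyloxy)benzamide, via dilithium alkoxide acetylide 8 (not isolated), via dilithium alkoxide ynolate 9 (not isolated)
Conditions: LiHMDS (2.2 equiv), THF, −78 °C; t-BuOOLi (from t-BuOOH/LiHMDS), −78 → 0 °C; TIPSOTf (2.5 equiv), −78 → 0 °C; Et3N-deactivated silica
Reagents that add atoms: tert-butyl hydroperoxide, CC(C)(C)OO; triisopropylsilyl trifluoromethanesulfonate, CC(C)[Si](OS(=O)(=O)C(F)(F)F)(C(C)C)C(C)C
Why: Oxidation of the lithium acetylide by lithium tert-butyl peroxide (electrophilic oxygen transfer to an acetylide) should give the lithium ynolate, which TIPSOTf silylates on oxygen together with the alkoxide, while the alkoxide charge suppresses deprotonation of the adjacent propargylic C–H and the amide offers no leaving group for lactonisation under base.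

Step 6
Reactants: 11 propyne; 12 trichloroacetyl chloride
Product: 14 4,4-dichloro-3-methylcyclobut-2-en-1-one, via dichloroketene 13 (not isolated)
Conditions: Zn(Cu), DME, Et2O, 0 °C → rt, excess propyne
Reagents that add atoms: none
Why: Dichloroketene generated by zinc dechlorination of the acid chloride should undergo a regioselective [2+2] cycloaddition with the terminal alkyne, the unsubstituted alkyne carbon bonding to the ketene carbonyl carbon so that the methyl group ends on C3 next to CCl2.

Step 7
Reactants: 14 4,4-dichloro-3-methylcyclobut-2-en-1-one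
Product: 15 rac-4-chloro-3-methylcyclobut-2-en-1-one
Conditions: Zn dust (1.1 equiv), AcOH, TMEDA, EtOH, 0 °C
Reagents that add atoms: none
Why: Reductive dechlorination of an α,α-dichloroketone by zinc in acetic acid removes the first chlorine much faster than the second, so limiting zinc at 0 °C should stop at the monochloride, whose C4 stereocentre is racemic and is lost on ring opening.

Step 8
Reactants: 10 rac-N,N-diethyl-2-[1,3-bis(triisopropylsilyloxy)prop-2-yn-1-yl]-3-methoxy-5-(triisopropylsilyloxy)benzamide; 15 rac-4-chloro-3-methylcyclobut-2-en-1-one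
Product: 20 rac-N,N-diethyl-2-{[3-chloro-2-hydroxy-4-methyl-6-(triisopropylsilyloxy)phenyl](triisopropylsilyloxy)methyl}-3-methoxy-5-(triisopropylsilyloxy)benzamide, via chlorovinylketene 16 (not isolated), via vinylcyclobutenone 17 (not isolated), via dienylketene 18 (not isolated), via cyclohexadienone 19 (not isolated)
Conditions: toluene, 80 °C, then 110 °C; 15 in 1.5-fold excess
Reagents that add atoms: none
Why: Thermal conrotatory 4π opening of 15 (chlorine rotating outward) gives chlorovinylketene 16, whose carbonyl carbon is attacked by the alkyne carbon β to oxygen of 10, so that a regiospecific [2+2] cycloaddition forms C6'–C1' and C2'–C3' and gives vinylcyclobutenone 17. A second 4π opening gives dienylketene 18, and ring B closes by a thermal disrotatory 6π electrocyclisation that re-forms C5'–C6' (six-membered carbocycle, all six ring atoms in the pericyclic array), after which dienone 19 tautomerises to the phenol. The closest known reaction type is the Danheiser benzannulation of cyclobutenones with triisopropylsiloxyalkynes, here with a 4-chloro partner. No stereocentre is created: the sp3 ring carbons of 17 and 19 are transient, and the benzhydryl carbon is untouched, stays racemic and is removed in step 10. The step needs regioselectivity, which the polarisation of the ynol ether secures (free OH on C6' beside C5'–Cl, silyl ether on C2'), and chemoselectivity, which the neutral thermal conditions secure for the amide and all silyl ethers; the unsubstituted ketene carbon (future C3'–H) keeps the cycloaddition open to the branched alkyne, and the flanked C6'–OH should resist acylation by excess ketene.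

Step 9
Reactants: 20 rac-N,N-diethyl-2-{[3-chloro-2-hydroxy-4-methyl-6-(triisopropylsilyloxy)phenyl](triisopropylsilyloxy)methyl}-3-methoxy-5-(triisopropylsilyloxy)benzamide
Product: 22 rac-3-[3-chloro-2-hydroxy-4-methyl-6-(triisopropylsilyloxy)phenyl]-4-methoxy-6-(triisopropylsilyloxy)isobenzofuran-1(3H)-one, via iminium ether tosylate 21 (not isolated)
Conditions: TsOH·H2O (1.2 equiv), toluene, 60 °C
Reagents that add atoms: water, O
Why: Acid should ionise the doubly benzylic silyl ether (cation stabilised by the ortho-hydroxy, ortho-silyloxy ring B), the neighbouring amide oxygen closes the five-membered ring and water hydrolyses the iminium ether, which is the acid-mediated lactonisation of ortho-(hydroxyalkyl)benzamides to phthalides, with C3 remaining racemic and the aryl TIPS ethers stable to the acid.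

Step 10
Reactants: 22 rac-3-[3-chloro-2-hydroxy-4-methyl-6-(triisopropylsilyloxy)phenyl]-4-methoxy-6-(triisopropylsilyloxy)isobenzofuran-1(3H)-one
Product: 25 2-[3-chloro-2-hydroxy-4-methyl-6-(triisopropylsilyloxy)benzoyl]-3-methoxy-5-(triisopropylsilyloxy)benzoic acid, via dipotassium dianion 23 (not isolated), via hydroperoxide dipotassium salt 24 (not isolated)
Conditions: KHMDS (2.3 equiv), THF, −78 °C; O2; P(OEt)3; 1 M HCl
Reagents that add atoms: dioxygen, O=O
Why: KHMDS should form the phenoxide and then remove the doubly benzylic C3–H, whose anion is stabilised through the lactone carbonyl, and carbanion oxygenation with O2 followed by phosphite reduction of the hydroperoxide gives the 3-hydroxyphthalide, the ring tautomer of the keto acid, so the only stereocentre is erased.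

Step 11
Reactants: 25 2-[3-chloro-2-hydroxy-4-methyl-6-(triisopropylsilyloxy)benzoyl]-3-methoxy-5-(triisopropylsilyloxy)benzoic acid
Product: 26 methyl 2-[3-chloro-2-hydroxy-4-methyl-6-(triisopropylsilyloxy)benzoyl]-3-methoxy-5-(triisopropylsilyloxy)benzoate
Conditions: TMSCHN2, toluene/MeOH, 0 °C
Reagents that add atoms: trimethylsilyldiazomethane, C[Si](C)(C)C=[N+]=[N-]
Why: Diazoalkane esterification should methylate the carboxylic acid far faster than the hindered, hydrogen-bonded phenol and gives the normal ester from the open keto acid form.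

Step 12
Reactants: 26 methyl 2-[3-chloro-2-hydroxy-4-methyl-6-(triisopropylsilyloxy)benzoyl]-3-methoxy-5-(triisopropylsilyloxy)benzoate
Product: 27 monochlorosulochrin, methyl 2-(3-chloro-2,6-dihydroxy-4-methylbenzoyl)-5-hydroxy-3-methoxybenzoate
Conditions: TBAF, AcOH, THF, 0 °C
Reagents that add atoms: none
Why: Fluoride-mediated desilylation cleaves aryl triisopropylsilyl ethers rapidly, and acetic acid buffering should keep the liberated phenoxides from attacking the neighbouring ester or ketone.

Compound list
1 | methyl 3-hydroxy-5-methoxybenzoate | COC(=O)c1cc(O)cc(OC)c1 | starting material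
2 | methyl 3-methoxy-5-(triisopropylsilyloxy)benzoate | COC(=O)c1cc(OC)cc(O[Si](C(C)C)(C(C)C)C(C)C)c1 | intermediate
3 | N,N-diethyl-3-methoxy-5-(triisopropylsilyloxy)benzamide | CCN(CC)C(=O)c1cc(OC)cc(O[Si](C(C)C)(C(C)C)C(C)C)c1 | intermediate
4 | N,N-diethyl-2-lithio-3-methoxy-5-(triisopropylsilyloxy)benzamide (aryllithium, not isolated) | CCN(CC)C(=O)c1cc(O[Si](C(C)C)(C(C)C)C(C)C)cc(OC)c1[Li] | intermediate
5 | N,N-diethyl-2-formyl-3-methoxy-5-(triisopropylsilyloxy)benzamide | CCN(CC)C(=O)c1cc(O[Si](C(C)C)(C(C)C)C(C)C)cc(OC)c1C=O | intermediate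
6 | ethynylmagnesium bromide | C#C[Mg]Br | starting material
7 | rac-N,N-diethyl-2-(1-hydroxyprop-2-yn-1-yl)-3-methoxy-5-(triisopropylsilyloxy)benzamide | CCN(CC)C(=O)c1cc(O[Si](C(C)C)(C(C)C)C(C)C)cc(OC)c1C(O)C#C | intermediate
8 | dilithium alkoxide acetylide of 7 (racemic, not isolated) | CCN(CC)C(=O)c1cc(O[Si](C(C)C)(C(C)C)C(C)C)cc(OC)c1C(O[Li])C#C[Li] | intermediate
9 | dilithium alkoxide ynolate (racemic, not isolated) | CCN(CC)C(=O)c1cc(O[Si](C(C)C)(C(C)C)C(C)C)cc(OC)c1C(O[Li])C#CO[Li] | intermediate
10 | rac-N,N-diethyl-2-[1,3-bis(triisopropylsilyloxy)prop-2-yn-1-yl]-3-methoxy-5-(triisopropylsilyloxy)benzamide | CCN(CC)C(=O)c1cc(O[Si](C(C)C)(C(C)C)C(C)C)cc(OC)c1C(O[Si](C(C)C)(C(C)C)C(C)C)C#CO[Si](C(C)C)(C(C)C)C(C)C | intermediate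
11 | propyne | CC#C | starting material
12 | trichloroacetyl chloride | ClC(Cl)(Cl)C(Cl)=O | starting material
13 | dichloroketene (not isolated) | ClC(Cl)=C=O | intermediate
14 | 4,4-dichloro-3-methylcyclobut-2-en-1-one | CC1=CC(=O)C1(Cl)Cl | intermediate
15 | rac-4-chloro-3-methylcyclobut-2-en-1-one | CC1=CC(=O)C1Cl | intermediate
16 | (E)-4-chloro-3-methylbuta-1,3-dien-1-one (chlorovinylketene, not isolated) | O=C=C/C(C)=C/Cl | intermediate
17 | 4-[(E)-2-chloro-1-methylvinyl]-3-(triisopropylsilyloxy)cyclobut-2-en-1-one carrying at C2 the ring A CH(OTIPS) group of 10 (diastereomer mixture, not isolated) | O=C1C(C(O[Si](C(C)C)(C(C)C)C(C)C)c2c(OC)cc(O[Si](C(C)C)(C(C)C)C(C)C)cc2C(=O)N(CC)CC)=C(O[Si](C(C)C)(C(C)C)C(C)C)C1/C(C)=C/Cl | intermediate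
18 | dienylketene: 6-chloro-5-methyl-3-(triisopropylsilyloxy)hexa-1,3,5-trien-1-one carrying at C2 the ring A CH(OTIPS) group, ketene and chlorovinyl termini cis on the central C=C (not isolated) | O=C=C(C(O[Si](C(C)C)(C(C)C)C(C)C)c1c(OC)cc(O[Si](C(C)C)(C(C)C)C(C)C)cc1C(=O)N(CC)CC)/C(O[Si](C(C)C)(C(C)C)C(C)C)=C\C(C)=C\Cl | intermediate
19 | 6-chloro-5-methyl-3-(triisopropylsilyloxy)cyclohexa-2,4-dien-1-one carrying at C2 the ring A CH(OTIPS) group (diastereomer mixture, not isolated) | O=C1C(C(O[Si](C(C)C)(C(C)C)C(C)C)c2c(OC)cc(O[Si](C(C)C)(C(C)C)C(C)C)cc2C(=O)N(CC)CC)=C(O[Si](C(C)C)(C(C)C)C(C)C)C=C(C)C1Cl | intermediate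
20 | rac-N,N-diethyl-2-{[3-chloro-2-hydroxy-4-methyl-6-(triisopropylsilyloxy)phenyl](triisopropylsilyloxy)methyl}-3-methoxy-5-(triisopropylsilyloxy)benzamide | CCN(CC)C(=O)c1cc(O[Si](C(C)C)(C(C)C)C(C)C)cc(OC)c1C(O[Si](C(C)C)(C(C)C)C(C)C)c1c(O[Si](C(C)C)(C(C)C)C(C)C)cc(C)c(Cl)c1O | intermediate
21 | rac-3-aryl-1-(diethyliminio)-4-methoxy-6-(triisopropylsilyloxy)-1,3-dihydroisobenzofuran tosylate, aryl = 3-chloro-2-hydroxy-4-methyl-6-(triisopropylsilyloxy)phenyl (not isolated) | CC[N+](CC)=C1OC(c2c(O[Si](C(C)C)(C(C)C)C(C)C)cc(C)c(Cl)c2O)c2c(OC)cc(O[Si](C(C)C)(C(C)C)C(C)C)cc12.Cc1ccc(cc1)S(=O)(=O)[O-] | intermediate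
22 | rac-3-[3-chloro-2-hydroxy-4-methyl-6-(triisopropylsilyloxy)phenyl]-4-methoxy-6-(triisopropylsilyloxy)isobenzofuran-1(3H)-one | COc1cc(O[Si](C(C)C)(C(C)C)C(C)C)cc2C(=O)OC(c3c(O[Si](C(C)C)(C(C)C)C(C)C)cc(C)c(Cl)c3O)c12 | intermediate
23 | dipotassium phenoxide C3-carbanion of 22 (not isolated) | COc1cc(O[Si](C(C)C)(C(C)C)C(C)C)cc2C(=O)O[C-](c3c(O[Si](C(C)C)(C(C)C)C(C)C)cc(C)c(Cl)c3[O-])c12.[K+].[K+] | intermediate
24 | dipotassium salt of the 3-hydroperoxyphthalide (racemic, not isolated) | COc1cc(O[Si](C(C)C)(C(C)C)C(C)C)cc2C(=O)OC(O[O-])(c3c(O[Si](C(C)C)(C(C)C)C(C)C)cc(C)c(Cl)c3[O-])c12.[K+].[K+] | intermediate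
25 | 2-[3-chloro-2-hydroxy-4-methyl-6-(triisopropylsilyloxy)benzoyl]-3-methoxy-5-(triisopropylsilyloxy)benzoic acid (open form of the 3-hydroxyphthalide) | COc1cc(O[Si](C(C)C)(C(C)C)C(C)C)cc(C(O)=O)c1C(=O)c1c(O[Si](C(C)C)(C(C)C)C(C)C)cc(C)c(Cl)c1O | intermediate
26 | methyl 2-[3-chloro-2-hydroxy-4-methyl-6-(triisopropylsilyloxy)benzoyl]-3-methoxy-5-(triisopropylsilyloxy)benzoate | COC(=O)c1cc(O[Si](C(C)C)(C(C)C)C(C)C)cc(OC)c1C(=O)c1c(O[Si](C(C)C)(C(C)C)C(C)C)cc(C)c(Cl)c1O | intermediate
27 | monochlorosulochrin, methyl 2-(3-chloro-2,6-dihydroxy-4-methylbenzoyl)-5-hydroxy-3-methoxybenzoate (achiral) | COC(=O)c1cc(O)cc(OC)c1C(=O)c1c(O)cc(C)c(Cl)c1O | target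

Total step count: 12. Longest linear sequence: 10 steps (steps 1–5 and 8–12, from compound 1); the cyclobutenone branch adds 2 steps (6 and 7).

Steps most likely to fail

Step 8. The allylic α-chloroketone may ionise or lose HCl before it ring-opens, the chlorovinylketene may dimerise faster than it adds to the branched alkyne, and the new phenol may be acylated by excess ketene. The fallback moves the chlorine to a later stage and sets out from 14 and 10. Exhaustive zinc reduction of 14 (excess Zn, AcOH, TMEDA, EtOH, rt) gives 3-methylcyclobut-2-en-1-one F1, a proven type of benzannulation partner. Heating F1 with 10 as in step 8 should give the chlorine-free phenol rac-N,N-diethyl-2-{[2-hydroxy-4-methyl-6-(triisopropylsilyloxy)phenyl](triisopropylsilyloxy)methyl}-3-methoxy-5-(triisopropylsilyloxy)benzamide F2. Amine-catalysed ortho-chlorination of the free phenol (SO2Cl2, catalytic secondary amine, NaHCO3, toluene, 0 °C) then comes back to the route at 20. The free phenol ring is the most nucleophilic ring, and chlorination at its other open position would still lead to 27 after desilylation, because ring B of the target is symmetric about the C1'–C4' axis.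

Step 5. Proton transfer from the propargylic, benzylic C–H to the acetylide (with propargyl–allenyl isomerisation), sluggish oxygen transfer to a hindered aggregated acetylide, or ionisation of the γ-silyloxy siloxyalkyne on silica may erode the step. The fallback makes the siloxyalkyne on a fragment without ring A and joins ring A afterwards; it sets out from 3 and 15. Kowalski ester homologation of commercial ethyl diethoxyacetate (CH2Br2/LiTMP, then n-BuLi, then TIPSCl) gives 3,3-diethoxy-1-(triisopropylsilyloxy)prop-1-yne F3. Benzannulation of F3 with 15 under the conditions of step 8 should give 2-chloro-6-(diethoxymethyl)-3-methyl-5-(triisopropylsilyloxy)phenol F4. Mild acetal hydrolysis (PPTS, wet acetone) gives 3-chloro-2-hydroxy-4-methyl-6-(triisopropylsilyloxy)benzaldehyde F5. The lithium phenoxide of F5 (LiHMDS) is treated with aryllithium 4, made from 3 as in step 3, to give rac-N,N-diethyl-2-{[3-chloro-2-hydroxy-4-methyl-6-(triisopropylsilyloxy)phenyl](hydroxy)methyl}-3-methoxy-5-(triisopropylsilyloxy)benzamide F6. Acid lactonisation under the conditions of step 9 then comes back to the route at 22.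

Step 10. Deprotonation of the crowded C3–H may be slow, the carbanion may undergo 1,4 O→C silyl migration from the ortho silyl ether, and the electron-rich phenoxide may be oxidised by O2. The fallback avoids carbanion chemistry and sets out from 22. Reduction of the lactone with LiBH4 (THF, 0 °C → rt) gives rac-2-chloro-6-{hydroxy[2-(hydroxymethyl)-6-methoxy-4-(triisopropylsilyloxy)phenyl]methyl}-3-methyl-5-(triisopropylsilyloxy)phenol F7. Swern oxidation, which activates both carbinols at −78 °C before either carbonyl forms and so avoids lactol formation, gives 2-[3-chloro-2-hydroxy-4-methyl-6-(triisopropylsilyloxy)benzoyl]-3-methoxy-5-(triisopropylsilyloxy)benzaldehyde F8. Pinnick oxidation (NaClO2, NaH2PO4, 2-methyl-2-butene) then comes back to the route at 25.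

Further compounds
F1 | step 8 | 3-methylcyclobut-2-en-1-one | CC1=CC(=O)C1
F2 | step 8 | rac-N,N-diethyl-2-{[2-hydroxy-4-methyl-6-(triisopropylsilyloxy)phenyl](triisopropylsilyloxy)methyl}-3-methoxy-5-(triisopropylsilyloxy)benzamide | CCN(CC)C(=O)c1cc(O[Si](C(C)C)(C(C)C)C(C)C)cc(OC)c1C(O[Si](C(C)C)(C(C)C)C(C)C)c1c(O[Si](C(C)C)(C(C)C)C(C)C)cc(C)cc1O
F3 | step 5 | 3,3-diethoxy-1-(triisopropylsilyloxy)prop-1-yne | CCOC(OCC)C#CO[Si](C(C)C)(C(C)C)C(C)C
F4 | step 5 | 2-chloro-6-(diethoxymethyl)-3-methyl-5-(triisopropylsilyloxy)phenol | CCOC(OCC)c1c(O[Si](C(C)C)(C(C)C)C(C)C)cc(C)c(Cl)c1O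
F5 | step 5 | 3-chloro-2-hydroxy-4-methyl-6-(triisopropylsilyloxy)benzaldehyde | O=Cc1c(O[Si](C(C)C)(C(C)C)C(C)C)cc(C)c(Cl)c1O
F6 | step 5 | rac-N,N-diethyl-2-{[3-chloro-2-hydroxy-4-methyl-6-(triisopropylsilyloxy)phenyl](hydroxy)methyl}-3-methoxy-5-(triisopropylsilyloxy)benzamide | CCN(CC)C(=O)c1cc(O[Si](C(C)C)(C(C)C)C(C)C)cc(OC)c1C(O)c1c(O[Si](C(C)C)(C(C)C)C(C)C)cc(C)c(Cl)c1O
F7 | step 10 | rac-2-chloro-6-{hydroxy[2-(hydroxymethyl)-6-methoxy-4-(triisopropylsilyloxy)phenyl]methyl}-3-methyl-5-(triisopropylsilyloxy)phenol | COc1cc(O[Si](C(C)C)(C(C)C)C(C)C)cc(CO)c1C(O)c1c(O[Si](C(C)C)(C(C)C)C(C)C)cc(C)c(Cl)c1O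
F8 | step 10 | 2-[3-chloro-2-hydroxy-4-methyl-6-(triisopropylsilyloxy)benzoyl]-3-methoxy-5-(triisopropylsilyloxy)benzaldehyde | COc1cc(O[Si](C(C)C)(C(C)C)C(C)C)cc(C=O)c1C(=O)c1c(O[Si](C(C)C)(C(C)C)C(C)C)cc(C)c(Cl)c1O
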